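**Retrosynthetic overview**

1. 19 ⇒ 17 + 11: the C6–C7 bond is made last, by axial alkenylation of the ring peroxycarbenium ion, which sets C6.
2. 17 ⇒ 15: the only ring, the 1,2-dioxane, is closed as in the presumed biogenesis, by 6-exo conjugate addition of a C6 hydroperoxide (held as its methyl perketal) to the C2=C3 enoate. This sets C3 trans to C4 and is done before the side chain exists, so that the ring controls C6.
3. 15 ⇒ 13 + methyl acrylate (cross-metathesis); 13 and 11 (via alkyne 8) both come from one ester, 6, whose CH(Et) centre becomes C4 and C10.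
4. 6 ⇒ (R)-hept-4-en-3-ol 2 (Johnson–Claisen, 1,3-chirality transfer) ⇒ (E)-pent-2-enal + Et2Zn (catalytic asymmetric addition).
5. Ring order: one ring only (1,2-dioxane, step 7).

Assumption: the presumed biosynthesis is taken to be 6-exo conjugate addition of a C6 hydroperoxide onto the C2=C3 enoate of the open polyketide chain (plakortin type).

**Route**

Step 1
Reactants: 1 (E)-pent-2-enal
Product: 2 (3R,4E)-hept-4-en-3-ol
Conditions: Et2Zn (1.5 equiv), (2R)-(+)-3-exo-morpholinoisoborneol (4 mol %), hexanes/toluene, 0 °C; cold 1 M HCl work-up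
Reagents that add atoms: diethylzinc, CC[Zn]CC
Why: Ligand-accelerated catalytic asymmetric 1,2-addition of a dialkylzinc to an aldehyde: the amino alcohol–zinc catalyst of the series that gives (R)-1-phenylpropan-1-ol from benzaldehyde delivers ethyl to the Re face of the enal carbonyl, which sets C3 of 2 as R (about 90% ee or better expected for E-enals).

Step 2
Reactants: 2 (3R,4E)-hept-4-en-3-ol; 3 triethyl orthoacetate
Product: 6 ethyl (3R,4E)-3-ethylhept-4-enoate, via mixed orthoester 4 (not isolated), via ketene acetal 5 (not isolated)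
Conditions: 3 (6 equiv), EtCO2H (5 mol %), 140 °C, EtOH distilled off
Reagents that add atoms: none
Why: Johnson–Claisen rearrangement: ketene acetal 5 rearranges through a chair transition state with the carbinol ethyl group equatorial, so the E alkene is regenerated and the carbinol configuration is transferred suprafacially to the new CH(Et) centre (R), the centre that becomes both C4 and C10 of the target.

Step 3
Reactants: 6 ethyl (3R,4E)-3-ethylhept-4-enoate
Product: 8 (4R,5E)-4-ethyloct-5-en-1-yne, via aldehyde 7 (not isolated)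
Conditions: iBu2AlH (1.05 equiv), CH2Cl2, −78 °C; then MeOH, K2CO3, dimethyl (1-diazo-2-oxopropyl)phosphonate, −78 °C → rt
Reagents that add atoms: dimethyl (1-diazo-2-oxopropyl)phosphonate (Ohira–Bestmann reagent), CC(=O)C(=[N+]=[N-])P(=O)(OC)OC
Why: Half-reduction of the ester by iBu2AlH at −78 °C gives the aluminium hemiacetal that releases aldehyde 7 on methanolysis, and Ohira–Bestmann (Seyferth–Gilbert) homologation in the same flask gives the terminal alkyne, the stereocentre being beta to the carbonyl and therefore not epimerisable.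

Step 4
Reactants: 8 (4R,5E)-4-ethyloct-5-en-1-yne
Product: 11 potassium trifluoro[(1E,4R,5E)-4-ethyl-2-methylocta-1,5-dien-1-yl]borate, via alkenylalane 9 (not isolated), via pinacol boronate 10 (not isolated)
Conditions: AlMe3 (2.0 equiv), Cp2ZrCl2 (0.2 equiv), CH2Cl2, 0 °C → rt; then iPrOBpin, −20 °C → rt; then aq KHF2, MeOH, rt; salt extracted into acetone
Reagents that add atoms: trimethylaluminium, C[Al](C)C; 2-isopropoxy-4,4,5,5-tetramethyl-1,3,2-dioxaborolane, CC(C)OB1OC(C)(C)C(C)(C)O1; potassium hydrogen difluoride, [K+].[F-].F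
Why: Negishi zirconium-catalysed carboalumination adds methyl and aluminium syn across the terminal alkyne with aluminium on the terminal carbon (the 1,2-disubstituted alkene does not react), the alkenyl group is then transferred from aluminium to boron with retention and KHF2 turns the boronate into the crystalline trifluoroborate, so the 1E geometry follows from the syn addition and no stereocentre is touched.

Step 5
Reactants: 6 ethyl (3R,4E)-3-ethylhept-4-enoate
Product: 13 (5R,6E)-5-ethylnon-6-en-3-one, via Weinreb amide 12 (not isolated)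
Conditions: MeNH(OMe)·HCl (1.5 equiv), iPrMgCl (3.0 equiv), THF, −20 °C; then EtMgBr (3 equiv), −20 → 0 °C; 1 M HCl work-up
Reagents that add atoms: ethylmagnesium bromide, CC[Mg]Br
Why: One-flask Weinreb ketone synthesis: the chloromagnesium amide of N,O-dimethylhydroxylamine converts the ester into amide 12, whose chelated tetrahedral adduct with EtMgBr cannot over-add and collapses to the ethyl ketone on work-up, leaving the beta stereocentre untouched.

Step 6
Reactants: 13 (5R,6E)-5-ethylnon-6-en-3-one; 14 methyl acrylate
Product: 15 methyl (2E,4R)-4-ethyl-6-oxooct-2-enoate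
Conditions: 14 (8 equiv), second-generation Hoveyda–Grubbs catalyst RuCl2(SIMes)(=CH-C6H4-2-OiPr) (5 mol %), 1,4-benzoquinone (10 mol %), CH2Cl2, 40 °C
Reagents that add atoms: none
Why: Olefin cross-metathesis: the ethyl-capped alkene is exchanged for the acrylate terminus with loss of volatile but-1-ene, the conjugated enoate forming E-selectively, and the allylic stereocentre is preserved because benzoquinone suppresses ruthenium hydride isomerisation.

Step 7
Reactants: 15 methyl (2E,4R)-4-ethyl-6-oxooct-2-enoate
Product: 17 methyl 2-[(3S,4R)-4,6-diethyl-6-methoxy-1,2-dioxan-3-yl]acetate (C6 epimers), via hydroperoxy ketal 16 (not isolated)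
Conditions: urea–H2O2 (4 equiv), Sc(OTf)3 (10 mol %), MeOH, rt; then Et2NH (0.5 equiv), CF3CH2OH, rt
Reagents that add atoms: hydrogen peroxide (as its urea adduct), OO; methanol, CO
Why: Sc(OTf)3-catalysed perketalisation of the ketone with H2O2 and MeOH gives hydroperoxy ketal 16, and amine-promoted 6-exo conjugate addition of the hydroperoxide to the enoate (peroxy-Michael addition, the ring closure presumed in the biogenesis) passes through a chair transition state with the C4 ethyl group and the enoate arm both equatorial, which sets C3 as S, trans to C4, while C6 stays an epimer mixture that is erased in step 8.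

Step 8
Reactants: 17 methyl 2-[(3S,4R)-4,6-diethyl-6-methoxy-1,2-dioxan-3-yl]acetate; 11 potassium trifluoro[(1E,4R,5E)-4-ethyl-2-methylocta-1,5-dien-1-yl]borate
Product: 19 methyl 2-[(3S,4R,6S)-4,6-diethyl-6-[(1E,4R,5E)-4-ethyl-2-methylocta-1,5-dien-1-yl]-1,2-dioxan-3-yl]acetate (target CNP0243167.2), via alkenyldifluoroborane 18 (not isolated)
Conditions: 11 (1.5 equiv), BF3·OEt2 (2 equiv), CH2Cl2/MeCN 4:1, −40 → −10 °C; cold aq NaHCO3 quench
Reagents that add atoms: none
Why: Proposed new method: BF3 abstracts fluoride from 11 to give alkenyldifluoroborane 18, whose boron binds the ketal methoxy group of 17 and ionises it to a ring peroxycarbenium ion paired with the alkenyl(methoxy)difluoroborate, and the electron-rich C7 of that borate (attack leaves a tertiary, boron-stabilised β-cation) adds to C6 along the axial trajectory of the half-chair that keeps the C3 and C4 substituents pseudo-equatorial, that is anti to the C4 ethyl group and syn to the C3 side chain, which sets C6 as S before boron is lost with retention of the 7E geometry; the closest known reaction types are the Lewis acid-mediated substitution of 3-alkoxy-1,2-dioxolanes and 1,2-dioxanes by allylsilanes and silyl ketene acetals through peroxycarbenium ions and the BF3-mediated coupling of alkenyltrifluoroborates with acetals.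

**Compound list**

1 | (E)-pent-2-enal | CC/C=C/C=O | starting material
2 | (3R,4E)-hept-4-en-3-ol | CC/C=C/[C@H](O)CC | intermediate
3 | triethyl orthoacetate (1,1,1-triethoxyethane) | CC(OCC)(OCC)OCC | starting material
4 | (3R,4E)-3-(1,1-diethoxyethoxy)hept-4-ene (mixed orthoester) | CC/C=C/[C@H](OC(C)(OCC)OCC)CC | intermediate
5 | (3R,4E)-3-[(1-ethoxyethenyl)oxy]hept-4-ene (ketene acetal) | CC/C=C/[C@H](OC(=C)OCC)CC | intermediate
6 | ethyl (3R,4E)-3-ethylhept-4-enoate | CC/C=C/[C@H](CC)CC(=O)OCC | intermediate
7 | (3R,4E)-3-ethylhept-4-enal | CC/C=C/[C@H](CC)CC=O | intermediate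
8 | (4R,5E)-4-ethyloct-5-en-1-yne | CC/C=C/[C@H](CC)CC#C | intermediate
9 | [(1E,4R,5E)-4-ethyl-2-methylocta-1,5-dien-1-yl]dimethylalumane (alkenylalane) | CC/C=C/[C@H](CC)C/C(C)=C/[Al](C)C | intermediate
10 | 2-[(1E,4R,5E)-4-ethyl-2-methylocta-1,5-dien-1-yl]-4,4,5,5-tetramethyl-1,3,2-dioxaborolane (pinacol boronate) | CC/C=C/[C@H](CC)C/C(C)=C/B1OC(C)(C)C(C)(C)O1 | intermediate
11 | potassium trifluoro[(1E,4R,5E)-4-ethyl-2-methylocta-1,5-dien-1-yl]borate | CC/C=C/[C@H](CC)C/C(C)=C/[B-](F)(F)F.[K+] | intermediate
12 | (3R,4E)-3-ethyl-N-methoxy-N-methylhept-4-enamide (Weinreb amide) | CC/C=C/[C@H](CC)CC(=O)N(C)OC | intermediate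
13 | (5R,6E)-5-ethylnon-6-en-3-one | CC/C=C/[C@H](CC)CC(=O)CC | intermediate
14 | methyl acrylate | C=CC(=O)OC | starting material
15 | methyl (2E,4R)-4-ethyl-6-oxooct-2-enoate | COC(=O)/C=C/[C@H](CC)CC(=O)CC | intermediate
16 | methyl (2E,4R)-4-ethyl-6-hydroperoxy-6-methoxyoct-2-enoate (hydroperoxy ketal, C6 epimers) | COC(=O)/C=C/[C@H](CC)CC(CC)(OC)OO | intermediate
17 | methyl 2-[(3S,4R)-4,6-diethyl-6-methoxy-1,2-dioxan-3-yl]acetate (C6 epimers) | CCC1(OC)C[C@@H](CC)[C@H](CC(=O)OC)OO1 | intermediate
18 | [(1E,4R,5E)-4-ethyl-2-methylocta-1,5-dien-1-yl]difluoroborane (alkenyldifluoroborane) | CC/C=C/[C@H](CC)C/C(C)=C/B(F)F | intermediate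
19 | methyl 2-[(3S,4R,6S)-4,6-diethyl-6-[(1E,4R,5E)-4-ethyl-2-methylocta-1,5-dien-1-yl]-1,2-dioxan-3-yl]acetate | CC/C=C/[C@H](CC)C/C(C)=C/[C@]1(CC)C[C@@H](CC)[C@H](CC(=O)OC)OO1 | target

**Step count and risks**

Total step count: 8. Longest linear sequence: 6 (steps 1, 2, 5, 6, 7, 8; the side-chain branch is steps 1, 2, 3, 4, 8). Because both halves come from 6, a small enantiomeric impurity in 2 ends up mainly in diastereomers of 19 that can be removed, so the ee of 19 exceeds that of 2.

Three steps most likely to fail:

Step 8 (alkenylation of the peroxycarbenium ion). It is unprecedented with an alkenyl nucleophile; the ring may fragment under BF3, and the tertiary allylic C6–O bond of 19 can itself ionise if the quench is late. Fallback: make the C6–C7 bond before the peroxide is introduced, setting out from alkyne 8 and keto enoate 15. Carboalumination of 8 to alkenylalane 9 and iodinolysis give (1E,4R,5E)-4-ethyl-1-iodo-2-methylocta-1,5-diene F1. Iodine–lithium exchange with tBuLi (Et2O, −78 °C) gives [(1E,4R,5E)-4-ethyl-2-methylocta-1,5-dien-1-yl]lithium F2, which adds to the ketone of 15 at −78 °C to give methyl (2E,4R,7E,10R,11E)-4,6,10-triethyl-6-hydroxy-8-methyltetradeca-2,7,11-trienoate F3 as both C6 epimers. Perhydrolysis through the allyl cation (H2O2, cat. H2SO4, 0 °C) gives methyl (2E,4R,7E,10R,11E)-4,6,10-triethyl-6-hydroperoxy-8-methyltetradeca-2,7,11-trienoate F4. Et2NH in CF3CH2OH closes F4 by the same conjugate addition, and the fallback comes back to the route at 19, which is separated by HPLC from methyl 2-[(3S,4R,6R)-4,6-diethyl-6-[(1E,4R,5E)-4-ethyl-2-methylocta-1,5-dien-1-yl]-1,2-dioxan-3-yl]acetate F5. The price is no control at C6 and competing attack of H2O2 at C8.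

Step 7 (perketalisation and ring closure). The perketalisation is an equilibrium and 16 is fragile; the closure may also give some 3,4-cis isomer, which is removed by chromatography. Fallback: generate 16 irreversibly by ozonolysis instead of ketone perhydrolysis, setting out from 15. Wittig methylenation (Ph3P=CH2, THF, −78 → 0 °C) gives methyl (2E,4R)-4-ethyl-6-methylideneoct-2-enoate F6. Ozone in MeOH/CH2Cl2 at −78 °C attacks the electron-rich 1,1-disubstituted alkene in preference to the enoate, and methanol traps the carbonyl oxide, so the fallback comes back to the route at 16, which is closed with Et2NH to 17 as before.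

Step 6 (cross-metathesis). The alkene is internal and branched at the allylic position, so exchange may be slow or incomplete. Fallback: cleave and olefinate, setting out from 13. Ozonolysis (O3, CH2Cl2, −78 °C; Me2S) gives (2R)-2-ethyl-4-oxohexanal F7, which is used at once to avoid epimerisation. Wittig reaction with Ph3P=CHCO2Me (CH2Cl2, rt) gives the E enoate, and the fallback comes back to the route at 15.

**Further compounds**

F1 | step 8 | (1E,4R,5E)-4-ethyl-1-iodo-2-methylocta-1,5-diene | CC/C=C/[C@H](CC)C/C(C)=C/I
F2 | step 8 | [(1E,4R,5E)-4-ethyl-2-methylocta-1,5-dien-1-yl]lithium | CC/C=C/[C@H](CC)C/C(C)=C/[Li]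
F3 | step 8 | methyl (2E,4R,7E,10R,11E)-4,6,10-triethyl-6-hydroxy-8-methyltetradeca-2,7,11-trienoate (both C6 epimers) | CC/C=C/[C@H](CC)C/C(C)=C/C(O)(CC)C[C@@H](CC)/C=C/C(=O)OC
F4 | step 8 | methyl (2E,4R,7E,10R,11E)-4,6,10-triethyl-6-hydroperoxy-8-methyltetradeca-2,7,11-trienoate (both C6 epimers) | CC/C=C/[C@H](CC)C/C(C)=C/C(OO)(CC)C[C@@H](CC)/C=C/C(=O)OC
F5 | step 8 | methyl 2-[(3S,4R,6R)-4,6-diethyl-6-[(1E,4R,5E)-4-ethyl-2-methylocta-1,5-dien-1-yl]-1,2-dioxan-3-yl]acetate | CC/C=C/[C@H](CC)C/C(C)=C/[C@@]1(CC)C[C@@H](CC)[C@H](CC(=O)OC)OO1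
F6 | step 7 | methyl (2E,4R)-4-ethyl-6-methylideneoct-2-enoate | COC(=O)/C=C/[C@H](CC)CC(=C)CC
F7 | step 6 | (2R)-2-ethyl-4-oxohexanal | O=C[C@H](CC)CC(=O)CC
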